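**Retrosynthetic overview**

1. The target is the 8α-isovanillate of a trans-fused 5–7 bicycle. The C3–C4 oxirane, the ester and the C10 carbinol are introduced last, all from one dienone (C8=O; C6=C7, C1=C10, C3=C4).
2. The plan rests on the seven-membered ring (C1, C2, C6, C7, C8, C9, C10). A C8 carbonyl flanked by C6=C7 and, one CH2 (C9) away, by C1=C10 is the [3,3] product of a ketene C7=C8 on C6 and an isopropenyl group C10=C9 on C1, held cis on a cyclopropane C6–C2–C1 that is fused to the five-membered ring (C2–C3–C4–C5–C6).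
3. The ketene comes from Wolff rearrangement of an α-diazo isobutyl ketone on the bridgehead C6 (C6 moves from C8 to C7), so ring expansion and placement of the isopropyl group on C7 are one operation.
4. The bicyclo[3.1.0]hexene comes from methyl 3-oxocyclopent-1-enecarboxylate by asymmetric methallyl sulfonium ylide cyclopropanation (sets C2), C4 methylation and enol triflate reduction, Weinreb amide and isobutyl Grignard addition, then diazo transfer.
5. Ring order: five-membered ring (purchased), cyclopropane (step 2), seven-membered ring at the expense of the cyclopropane (step 9), oxiranes (steps 12 and 16).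

Key step: step 9

**Remarks**

- Numbering for all compounds: seven-membered ring C1–C2–C6–C7–C8–C9–C10, five-membered ring C2–C3–C4–C5–C6; isopropyl on C7, oxygen on C8, methyl on C4 and on C10. β is the face of H2 and α the opposite face. The target has 2β-H, 6α-H, 7α-isopropyl, 8α-O, 10α-OH and a 3α,4α-oxirane.
- Names of the bicyclo[3.1.0]hexanes use their own ring numbering (ester carbon = C1).
- Assumption: the (1R,4R,5R) sulfide is taken to give the (1S,5S,6R) cyclopropane; if the ylide induces the opposite sense, the equally available enantiomeric sulfide is used and nothing else changes.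

**Route**

Step 1
Reactants: 1 (1R,4R,5R)-isothiocineole; 2 3-bromo-2-methylprop-1-ene
Product: 3 (1R,4R,5R)-4,7,7-trimethyl-6-(2-methylprop-2-en-1-yl)-6-thiabicyclo[3.2.1]octan-6-ium tetrafluoroborate (allyl group on the exo lone pair of sulfur)
Conditions: NaBF4, CH2Cl2/H2O, 23 °C
Reagents that add atoms: sodium tetrafluoroborate, [Na+].F[B-](F)(F)F
Why: SN2 S-alkylation of the sulfide by the allylic bromide on the less hindered exo lone pair, with anion metathesis to the non-nucleophilic tetrafluoroborate, is the standard entry to allylic sulfonium salts.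

Step 2
Reactants: 3 sulfonium tetrafluoroborate; 4 methyl 3-oxocyclopent-1-ene-1-carboxylate
Product: 6 methyl (1S,5S,6R)-4-oxo-6-(prop-1-en-2-yl)bicyclo[3.1.0]hexane-1-carboxylate, via sulfonium ylide 5 (not isolated)
Conditions: KN(SiMe3)2, THF, −78 °C; then 4, −78 → −20 °C
Reagents that add atoms: none
Why: Michael-initiated ring closure (sulfonium ylide cyclopropanation): the allylide adds through its α-carbon to the doubly activated C2=C6 alkene and the enolate displaces the sulfide in a 3-exo-tet closure, which should place the isopropenyl group exo (anti to the five-membered ring, hence cis to the bridgehead ester), while the chiral sulfide selects the alkene face and so sets C1, C2 and C6 together.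

Step 3
Reactants: 6 keto ester
Product: 7 methyl (1S,3S,5S,6R)-3-methyl-4-oxo-6-(prop-1-en-2-yl)bicyclo[3.1.0]hexane-1-carboxylate (3-exo-methyl epimer drawn)
Conditions: LiN(i-Pr)2, THF, −78 °C; MeI, −78 → −40 °C
Reagents that add atoms: iodomethane, CI
Why: Enolate alkylation is regiospecific because only C4 carries removable α-hydrogens (C2 is a cyclopropane bridgehead, the ester carbon C6 is quaternary); the configuration of the new methyl-bearing centre, expected anti to the cyclopropane, is of no consequence since C4 becomes sp2 in step 4.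

Step 4
Reactants: 7 methyl ketone
Product: 8 methyl (1S,5S,6R)-3-methyl-6-(prop-1-en-2-yl)-4-(trifluoromethylsulfonyloxy)bicyclo[3.1.0]hex-3-ene-1-carboxylate
Conditions: KN(SiMe3)2, THF, −78 °C; PhNTf2, −78 → 0 °C
Reagents that add atoms: N-phenylbis(trifluoromethanesulfonimide), O=S(=O)(N(c1ccccc1)S(=O)(=O)C(F)(F)F)C(F)(F)F
Why: Enol triflate formation: deprotonation can again occur only at C4, so O-sulfonylation of the enolate fixes the double bond at C3=C4 without regiochemical ambiguity.

Step 5
Reactants: 8 enol triflate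
Product: 9 methyl (1R,5S,6R)-3-methyl-6-(prop-1-en-2-yl)bicyclo[3.1.0]hex-3-ene-1-carboxylate
Conditions: Pd(OAc)2 (cat.), PPh3, HCO2H, n-Bu3N, DMF, 60 °C
Reagents that add atoms: none
Why: Palladium-catalysed formate reduction of an enol triflate (oxidative addition to zerovalent palladium, formate exchange, decarboxylation to the palladium hydride, reductive elimination) replaces OTf by H; the mono-ester-activated vinylcyclopropane is not expected to ionise under these conditions.

Step 6
Reactants: 9 bicyclic ester
Product: 10 (1R,5S,6R)-N-methoxy-N,3-dimethyl-6-(prop-1-en-2-yl)bicyclo[3.1.0]hex-3-ene-1-carboxamide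
Conditions: MeNH(OMe)·HCl, i-PrMgCl, THF, −20 → 0 °C
Reagents that add atoms: N,O-dimethylhydroxylamine hydrochloride, CNOC.Cl
Why: Aminolysis of the ester by the chloromagnesium amide of N,O-dimethylhydroxylamine gives the Weinreb amide directly; the ester has no α-hydrogen and the strained ring is not touched.

Step 7
Reactants: 10 Weinreb amide; 11 isobutylmagnesium bromide
Product: 12 3-methyl-1-[(1R,5S,6R)-3-methyl-6-(prop-1-en-2-yl)bicyclo[3.1.0]hex-3-en-1-yl]butan-1-one
Conditions: THF, 0 °C; aq NH4Cl
Reagents that add atoms: none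
Why: Weinreb ketone synthesis: the Grignard reagent adds once to give a stable magnesium chelate that releases the ketone only on work-up.

Step 8
Reactants: 12 isobutyl ketone
Product: 14 2-diazo-3-methyl-1-[(1R,5S,6R)-3-methyl-6-(prop-1-en-2-yl)bicyclo[3.1.0]hex-3-en-1-yl]butan-1-one, via trifluoroacetyl diketone 13 (not isolated)
Conditions: LiN(SiMe3)2, THF, −78 °C; CF3CO2CH2CF3, −78 °C; aq HCl; then MeSO2N3, Et3N, H2O, MeCN, 23 °C
Reagents that add atoms: 2,2,2-trifluoroethyl trifluoroacetate, O=C(OCC(F)(F)F)C(F)(F)F (trifluoroacetyl group of 13, lost again); methanesulfonyl azide, CS(=O)(=O)N=[N+]=[N-] (the N2 unit of 14)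
Why: Detrifluoroacetylative (Regitz-type) diazo transfer: Claisen trifluoroacetylation of the only possible enolate activates the CH2 between carbonyl and isopropyl, and the sulfonyl azide then transfers N2 with loss of the trifluoroacetyl group as its N-sulfonyl amide; the enolate is acylated at −78 °C, where a cis-2-vinylcyclopropyl enolate should not yet undergo a [3,3] shift of its own.

Step 9
Reactants: 14 diazoketone
Product: 16 (2β-H)-7-isopropyl-4,10-dimethylbicyclo[5.3.0]deca-1(10),3,6-trien-8-one, via isopropyl ketene 15 (not isolated)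
Conditions: hν (310 nm), dry degassed THF, −40 °C; then 23 °C in the dark
Reagents that add atoms: none
Why: Excitation of the diazoketone expels N2 with 1,2-shift of the cyclopropane carbon C6 from C8 to C7 (Wolff rearrangement), giving the isopropyl ketene 15, whose C7=C8 bond stands cis, across the C6–C1 bond, to the exo isopropenyl group (C10=C9). This cis-divinylcyclopropane array then undergoes the strain-driven [3,3]-sigmatropic (Cope) shift through the boat transition state with C8 and C9 folded over C2–H, forming C8–C9 and cleaving C1–C6; the closest known reaction type is the tandem Wolff–Cope rearrangement of cis-vinylcyclopropyl diazoketones to fused cycloheptadienones, and the fully substituted, isopropyl-bearing diazo carbon is where this substrate goes beyond the usual diazomethyl ketones. The seven-membered ring is closed by this pericyclic ring expansion (the three-membered ring grows by the four atoms C7, C8, C9 and C10), which gives both ring alkenes (C6=C7, C1=C10) cis and the C8 carbonyl from the ketene carbon. No stereocentre is created; C2, set in step 2, takes no part in the bond changes and is kept because the medium is neutral and free of base, which matters since H2 of 16 is triply allylic and γ to the ketone. The step needs Wolff migration to outrun 1,2-hydrogen shift from the isopropyl CH and carbene addition to the isopropenyl group; this rests on direct photolysis (concerted migration from the s-cis diazoketone, good migratory aptitude of a cyclopropyl carbon) and on the absence of carbenoid-forming metals. Irradiation is stopped when the diazo compound is consumed and the Cope shift is completed in the dark, to limit light-induced 1,3-acyl shift of the β,γ-unsaturated ketone.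

Step 10
Reactants: 16 dienone
Product: 18 (2β-H,6α-H)-7α-isopropyl-4,10-dimethylbicyclo[5.3.0]deca-1(10),3-dien-8-one, via lithium enolate 17 (not isolated)
Conditions: Li, NH3(l)/THF, t-BuOH (1 equiv), −78 °C; isoprene; solid NH4Cl
Reagents that add atoms: none
Why: Dissolving-metal (Birch-type) conjugate reduction: protonation of the radical anion at the β-carbon C6 should occur on the α face to give the trans ring fusion, and kinetic axial protonation of the regiodefined enolate 17 at C7 on the β face, anti to H6, leaves the isopropyl group equatorial (α), which is also the more stable arrangement; the cold, buffered quench avoids base that could move C1=C10 into conjugation.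

Step 11
Reactants: 18 ketone
Product: 19 (2β-H,6α-H)-7α-isopropyl-4,10-dimethylbicyclo[5.3.0]deca-1(10),3-dien-8α-ol
Conditions: LiBH(s-Bu)3, THF, −78 °C; NaOH, H2O2, 0 °C
Reagents that add atoms: none
Why: Ketone reduction by a bulky trialkylborohydride: equatorial attack on the β face (the side of the axial H7), as with 2-isopropylcyclohexanones, should give the axial 8α-alcohol cis to the isopropyl group.

Step 12
Reactants: 19 dienol
Product: 20 (2β-H,6α-H)-1α,10α-epoxy-7α-isopropyl-4,10β-dimethylbicyclo[5.3.0]dec-3-en-8α-ol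
Conditions: VO(acac)2 (cat.), t-BuOOH, CH2Cl2, 0 → 23 °C
Reagents that add atoms: tert-butyl hydroperoxide, CC(C)(C)OO
Why: Hydroxyl-directed vanadium-catalysed epoxidation: the homoallylic 8α-OH binds the vanadium alkylperoxide and delivers oxygen to the α face of C1=C10 only, leaving the undirected C3=C4 alkene untouched and setting C1 and C10.

Step 13
Reactants: 20 epoxy alcohol
Product: 21 (2β-H,6α-H)-7α-isopropyl-4,10β-dimethylbicyclo[5.3.0]dec-3-ene-8α,10α-diol
Conditions: LiBHEt3, THF, 0 → 40 °C; NaOH, H2O2
Reagents that add atoms: none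
Why: Reductive epoxide opening (SN2, trans-diaxial): hydride attacks the less substituted C1 from the β face, which leaves the oxygen on C10 as the axial 10α tertiary alcohol with the methyl group β.

Step 14
Reactants: 22 isovanillic acid
Product: 24 3-(tert-butyldimethylsilyloxy)-4-methoxybenzoic acid, via bis-silyl derivative 23 (not isolated)
Conditions: t-BuMe2SiCl, imidazole, DMF, 23 °C; then AcOH/THF/H2O, 23 °C
Reagents that add atoms: tert-butyldimethylsilyl chloride, CC(C)(C)[Si](C)(C)Cl
Why: Silylation of phenol and acid followed by selective hydrolysis of the labile silyl ester leaves the phenol masked as its aryl silyl ether for the acylation.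

Step 15
Reactants: 21 diol; 24 silyl-protected isovanillic acid
Product: 26 (2β-H,6α-H)-10α-hydroxy-7α-isopropyl-4,10β-dimethylbicyclo[5.3.0]dec-3-en-8α-yl 3-(tert-butyldimethylsilyloxy)-4-methoxybenzoate, via acid chloride 25 (not isolated)
Conditions: 24, (COCl)2, cat. DMF, CH2Cl2, 0 → 23 °C, concentrate; then 21, Et3N, DMAP, CH2Cl2, 0 → 40 °C
Reagents that add atoms: oxalyl chloride, ClC(=O)C(=O)Cl (supplies the chlorine of 25; no atom of it remains in 26)
Why: Nucleophilic acyl substitution with DMAP catalysis: only the secondary 8α-OH is acylated, the tertiary 10α-OH being inert under these conditions, and the C8 configuration is retained.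

Step 16
Reactants: 26 ester
Product: 27 (2β-H,6α-H)-3α,4α-epoxy-10α-hydroxy-7α-isopropyl-4β,10β-dimethylbicyclo[5.3.0]decan-8α-yl 3-(tert-butyldimethylsilyloxy)-4-methoxybenzoate
Conditions: VO(acac)2 (cat.), t-BuOOH, CH2Cl2, 23 °C
Reagents that add atoms: tert-butyl hydroperoxide, CC(C)(C)OO
Why: Hydroxyl-directed vanadium-catalysed epoxidation: the axial 10α-OH, bishomoallylic to C3=C4 through C1 and C2, should deliver oxygen to the α face of the cyclopentene against the steric preference for the β face, setting C3 and C4.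

Step 17
Reactants: 27 silyl-protected epoxide
Product: 28 (2β-H,6α-H)-3α,4α-epoxy-10α-hydroxy-7α-isopropyl-4β,10β-dimethylbicyclo[5.3.0]decan-8α-yl 3-hydroxy-4-methoxybenzoate (target, CNP0106636.1)
Conditions: Bu4NF, AcOH, THF, 0 °C
Reagents that add atoms: none
Why: Fluoride-mediated cleavage of the aryl silyl ether, buffered with acetic acid so that ester and oxirane are not touched, releases the phenol.

**Compound list**

1 | (1R,4R,5R)-4,7,7-trimethyl-6-thiabicyclo[3.2.1]octane (isothiocineole) | C[C@@H]1CC[C@@H]2C[C@H]1SC2(C)C | starting material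
2 | 3-bromo-2-methylprop-1-ene | C=C(C)CBr | starting material
3 | (1R,4R,5R)-4,7,7-trimethyl-6-(2-methylprop-2-en-1-yl)-6-thiabicyclo[3.2.1]octan-6-ium tetrafluoroborate, S-allyl group exo | C[C@@H]1CC[C@@H]2C[C@H]1[S@@+](CC(C)=C)C2(C)C.F[B-](F)(F)F | intermediate
4 | methyl 3-oxocyclopent-1-ene-1-carboxylate | COC(=O)C1=CC(=O)CC1 | starting material
5 | sulfonium 2-methylallylide derived from 3 | C[C@@H]1CC[C@@H]2C[C@H]1[S@@+]([CH-]C(C)=C)C2(C)C | intermediate (not isolated)
6 | methyl (1S,5S,6R)-4-oxo-6-(prop-1-en-2-yl)bicyclo[3.1.0]hexane-1-carboxylate (isopropenyl exo, cis to the ester) | COC(=O)[C@]12CCC(=O)[C@H]1[C@@H]2C(C)=C | intermediate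
7 | methyl (1S,3S,5S,6R)-3-methyl-4-oxo-6-(prop-1-en-2-yl)bicyclo[3.1.0]hexane-1-carboxylate (3-exo-methyl epimer) | COC(=O)[C@]12C[C@H](C)C(=O)[C@H]1[C@@H]2C(C)=C | intermediate
8 | methyl (1S,5S,6R)-3-methyl-6-(prop-1-en-2-yl)-4-(trifluoromethylsulfonyloxy)bicyclo[3.1.0]hex-3-ene-1-carboxylate | COC(=O)[C@]12CC(C)=C(OS(=O)(=O)C(F)(F)F)[C@H]1[C@@H]2C(C)=C | intermediate
9 | methyl (1R,5S,6R)-3-methyl-6-(prop-1-en-2-yl)bicyclo[3.1.0]hex-3-ene-1-carboxylate | COC(=O)[C@]12CC(C)=C[C@H]1[C@@H]2C(C)=C | intermediate
10 | (1R,5S,6R)-N-methoxy-N,3-dimethyl-6-(prop-1-en-2-yl)bicyclo[3.1.0]hex-3-ene-1-carboxamide | CON(C)C(=O)[C@]12CC(C)=C[C@H]1[C@@H]2C(C)=C | intermediate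
11 | isobutylmagnesium bromide | CC(C)C[Mg]Br | starting material
12 | 3-methyl-1-[(1R,5S,6R)-3-methyl-6-(prop-1-en-2-yl)bicyclo[3.1.0]hex-3-en-1-yl]butan-1-one | CC(C)CC(=O)[C@]12CC(C)=C[C@H]1[C@@H]2C(C)=C | intermediate
13 | 4,4,4-trifluoro-2-isopropyl-1-[(1R,5S,6R)-3-methyl-6-(prop-1-en-2-yl)bicyclo[3.1.0]hex-3-en-1-yl]butane-1,3-dione (epimers at C2 of the dione, enol forms) | CC(C)C(C(=O)C(F)(F)F)C(=O)[C@]12CC(C)=C[C@H]1[C@@H]2C(C)=C | intermediate (not isolated)
14 | 2-diazo-3-methyl-1-[(1R,5S,6R)-3-methyl-6-(prop-1-en-2-yl)bicyclo[3.1.0]hex-3-en-1-yl]butan-1-one (isopropenyl exo, cis to the acyl group) | CC(C)C(=[N+]=[N-])C(=O)[C@]12CC(C)=C[C@H]1[C@@H]2C(C)=C | intermediate (key-step precursor)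
15 | 3-methyl-2-[(1R,5S,6R)-3-methyl-6-(prop-1-en-2-yl)bicyclo[3.1.0]hex-3-en-1-yl]but-1-en-1-one (isopropyl ketene) | CC(C)C(=C=O)[C@]12CC(C)=C[C@H]1[C@@H]2C(C)=C | intermediate (not isolated)
16 | (2β-H)-7-isopropyl-4,10-dimethylbicyclo[5.3.0]deca-1(10),3,6-trien-8-one | O=C1CC(C)=C[C@@H]2C=C(C)CC2=C1C(C)C | intermediate (key-step product)
17 | lithium enolate (C7=C8–OLi) of 18, 2β-H, 6α-H | [Li]OC1=C(C(C)C)[C@@H]2CC(C)=C[C@H]2C=C(C)C1 | intermediate (not isolated)
18 | (2β-H,6α-H)-7α-isopropyl-4,10-dimethylbicyclo[5.3.0]deca-1(10),3-dien-8-one | O=C1CC(C)=C[C@@H]2C=C(C)C[C@H]2[C@@H]1C(C)C | intermediate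
19 | (2β-H,6α-H)-7α-isopropyl-4,10-dimethylbicyclo[5.3.0]deca-1(10),3-dien-8α-ol | O[C@@H]1CC(C)=C[C@@H]2C=C(C)C[C@H]2[C@@H]1C(C)C | intermediate
20 | (2β-H,6α-H)-1α,10α-epoxy-7α-isopropyl-4,10β-dimethylbicyclo[5.3.0]dec-3-en-8α-ol | O[C@@H]1C[C@]3(C)O[C@@H]3[C@@H]2C=C(C)C[C@H]2[C@@H]1C(C)C | intermediate
21 | (2β-H,6α-H)-7α-isopropyl-4,10β-dimethylbicyclo[5.3.0]dec-3-ene-8α,10α-diol | O[C@@H]1C[C@](C)(O)C[C@@H]2C=C(C)C[C@H]2[C@@H]1C(C)C | intermediate
22 | isovanillic acid (3-hydroxy-4-methoxybenzoic acid) | COc1ccc(C(=O)O)cc1O | starting material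
23 | tert-butyldimethylsilyl 3-(tert-butyldimethylsilyloxy)-4-methoxybenzoate | COc1ccc(C(=O)O[Si](C)(C)C(C)(C)C)cc1O[Si](C)(C)C(C)(C)C | intermediate (not isolated)
24 | 3-(tert-butyldimethylsilyloxy)-4-methoxybenzoic acid | COc1ccc(C(=O)O)cc1O[Si](C)(C)C(C)(C)C | intermediate
25 | 3-(tert-butyldimethylsilyloxy)-4-methoxybenzoyl chloride | COc1ccc(C(=O)Cl)cc1O[Si](C)(C)C(C)(C)C | intermediate (not isolated)
26 | (2β-H,6α-H)-10α-hydroxy-7α-isopropyl-4,10β-dimethylbicyclo[5.3.0]dec-3-en-8α-yl 3-(tert-butyldimethylsilyloxy)-4-methoxybenzoate | COc1ccc(C(=O)O[C@@H]2C[C@](C)(O)C[C@@H]3C=C(C)C[C@H]3[C@@H]2C(C)C)cc1O[Si](C)(C)C(C)(C)C | intermediate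
27 | (2β-H,6α-H)-3α,4α-epoxy-10α-hydroxy-7α-isopropyl-4β,10β-dimethylbicyclo[5.3.0]decan-8α-yl 3-(tert-butyldimethylsilyloxy)-4-methoxybenzoate | COc1ccc(C(=O)O[C@@H]2C[C@](C)(O)C[C@H]3[C@@H](C[C@@]4(C)O[C@@H]34)[C@@H]2C(C)C)cc1O[Si](C)(C)C(C)(C)C | intermediate
28 | (2β-H,6α-H)-3α,4α-epoxy-10α-hydroxy-7α-isopropyl-4β,10β-dimethylbicyclo[5.3.0]decan-8α-yl 3-hydroxy-4-methoxybenzoate (CNP0106636.1) | COc1ccc(C(=O)O[C@@H]2C[C@](C)(O)C[C@H]3[C@@H](C[C@@]4(C)O[C@@H]34)[C@@H]2C(C)C)cc1O | target

**Step count**

Total: 17 steps. Longest linear sequence: 16 steps (steps 1–13 and 15–17); step 14 is the only branch.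

**Steps most likely to fail**

Step 9 (key step). What may go wrong: after loss of N2 the reaction may leak into the free-carbene channel (1,2-hydrogen shift from the isopropyl CH to a conjugated enone, or addition to the isopropenyl group), or the dienone may be consumed by further light absorption. The fallback leaves the route at ester 9 and returns at dienone 16. It takes the isopropyl group out of the Wolff event and runs the rearrangement in the dark. Saponification of 9 (LiOH, THF/H2O) gives (1R,5S,6R)-3-methyl-6-(prop-1-en-2-yl)bicyclo[3.1.0]hex-3-ene-1-carboxylic acid F1. (COCl)2 with cat. DMF gives the acid chloride F2, and CH2N2/Et3N (Et2O, 0 °C) gives the diazomethyl ketone F3 (Arndt–Eistert acylation). Silver-promoted Wolff rearrangement (AgO2CPh, Et3N, THF, 45 °C, ultrasound), the usual conditions for this tandem process with diazomethyl ketones, should give, through the aldoketene F4, the dienone without the isopropyl group, (2β-H)-4,10-dimethylbicyclo[5.3.0]deca-1(10),3,6-trien-8-one F5. α-Iodination of the enone (I2, pyridine, CH2Cl2) gives the 7-iodo dienone F6, and Negishi coupling with i-PrZnBr (PdCl2(dppf), THF, 23 °C) installs the isopropyl group on C7 to give 16.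

Step 2. What may go wrong: low enantiofacial discrimination by the chiral ylide on this cyclic, doubly activated acceptor, or its erosion by reversible betaine formation. The fallback leaves the route at 2 and 4 and returns at 6, by racemic cyclopropanation and enzymatic resolution. Tetrahydrothiophene and 2 give 1-(2-methylprop-2-en-1-yl)tetrahydrothiophenium bromide F7. Its ylide F8 (KN(SiMe3)2, THF, −78 °C) converts 4 into the racemic keto ester, that is 6 together with its enantiomer F9. NaBH4 (MeOH, 0 °C) attacks the ketone anti to the cyclopropane and gives the racemic endo alcohol, the (4R)-alcohol F10 of the wanted series and its (4S)-enantiomer F11. Lipase-catalysed acylation (Burkholderia cepacia lipase, vinyl acetate, t-BuOMe, 30 °C) should, by the usual size rule for secondary alcohols, acylate the (4R)-carbinol to the acetate F12 and leave F11. After chromatographic separation, methanolysis of F12 (K2CO3, MeOH) returns F10, and oxidation (Dess–Martin periodinane, CH2Cl2) gives enantiopure 6.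

Step 16. What may go wrong: the tertiary hydroxyl on C10 may fail to deliver the oxidant across the ring, so that the reagent attacks the sterically open β face of C3=C4 and gives the epimeric oxirane. The fallback leaves the route at 26 and returns at the target 28. It uses that same facial preference through a bromohydrin; a hydroxyl that cannot reach the alkene will not intercept the bromonium ion either. NBS in THF/H2O (0 °C) forms the bromonium ion on the β face and water opens it at the tertiary C4 from the α face, giving the 3β-bromo-4α-hydroxy compound F13. K2CO3 in MeOH (0 °C) closes the 3α,4α-oxirane by displacement of bromide with inversion at C3 and removes the aryl silyl ether in the same operation, giving 28.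

**Further compounds**

F1 | step 9 | (1R,5S,6R)-3-methyl-6-(prop-1-en-2-yl)bicyclo[3.1.0]hex-3-ene-1-carboxylic acid | OC(=O)[C@]12CC(C)=C[C@H]1[C@@H]2C(C)=C
F2 | step 9 | (1R,5S,6R)-3-methyl-6-(prop-1-en-2-yl)bicyclo[3.1.0]hex-3-ene-1-carbonyl chloride | ClC(=O)[C@]12CC(C)=C[C@H]1[C@@H]2C(C)=C
F3 | step 9 | 2-diazo-1-[(1R,5S,6R)-3-methyl-6-(prop-1-en-2-yl)bicyclo[3.1.0]hex-3-en-1-yl]ethan-1-one | [N-]=[N+]=CC(=O)[C@]12CC(C)=C[C@H]1[C@@H]2C(C)=C
F4 | step 9 | 2-[(1R,5S,6R)-3-methyl-6-(prop-1-en-2-yl)bicyclo[3.1.0]hex-3-en-1-yl]ethen-1-one (aldoketene, transient) | O=C=C[C@]12CC(C)=C[C@H]1[C@@H]2C(C)=C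
F5 | step 9 | (2β-H)-4,10-dimethylbicyclo[5.3.0]deca-1(10),3,6-trien-8-one | O=C1CC(C)=C[C@@H]2C=C(C)CC2=C1
F6 | step 9 | (2β-H)-7-iodo-4,10-dimethylbicyclo[5.3.0]deca-1(10),3,6-trien-8-one | O=C1CC(C)=C[C@@H]2C=C(C)CC2=C1I
F7 | step 2 | 1-(2-methylprop-2-en-1-yl)tetrahydrothiophenium bromide | C=C(C)C[S+]1CCCC1.[Br-]
F8 | step 2 | tetrahydrothiophenium 2-methylallylide (transient) | C=C(C)[CH-][S+]1CCCC1
F9 | step 2 | methyl (1R,5R,6S)-4-oxo-6-(prop-1-en-2-yl)bicyclo[3.1.0]hexane-1-carboxylate (enantiomer of 6) | COC(=O)[C@@]12CCC(=O)[C@@H]1[C@H]2C(C)=C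
F10 | step 2 | methyl (1S,4R,5S,6R)-4-hydroxy-6-(prop-1-en-2-yl)bicyclo[3.1.0]hexane-1-carboxylate | COC(=O)[C@]12CC[C@@H](O)[C@H]1[C@@H]2C(C)=C
F11 | step 2 | methyl (1R,4S,5R,6S)-4-hydroxy-6-(prop-1-en-2-yl)bicyclo[3.1.0]hexane-1-carboxylate | COC(=O)[C@@]12CC[C@H](O)[C@@H]1[C@H]2C(C)=C
F12 | step 2 | methyl (1S,4R,5S,6R)-4-acetoxy-6-(prop-1-en-2-yl)bicyclo[3.1.0]hexane-1-carboxylate | COC(=O)[C@]12CC[C@@H](OC(C)=O)[C@H]1[C@@H]2C(C)=C
F13 | step 16 | (2β-H,6α-H)-3β-bromo-4α,10α-dihydroxy-7α-isopropyl-4β,10β-dimethylbicyclo[5.3.0]decan-8α-yl 3-(tert-butyldimethylsilyloxy)-4-methoxybenzoate | COc1ccc(C(=O)O[C@@H]2C[C@](C)(O)C[C@H]3[C@@H](C[C@@](C)(O)[C@@H]3Br)[C@@H]2C(C)C)cc1O[Si](C)(C)C(C)(C)C
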